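Readings and results were generated by integration with constants of no real substance; noise was put on by code.

Two questions stand for the flask, and both need a count of chains that no earlier run shows.

common to all: free monomer 0.50 M
- midnight: transfer agent 0.015 M; initiator 4.6 mol%; run made earlier
- summer: transfer agent 0.015 M; initiator 10 mol%; run made earlier
- flask: transfer agent 0.0150 M; initiator 6.8 mol%; time 10 h

- midnight (time / h: monomer in chains / %, free monomer / %): 0.500: 20, 79; 1.50: 39, 59; 3.00: 52, 43; 4.00: 63, 36; 6.00: 75, 23
- summer (time / h: monomer in chains / %, free monomer / %): 0.500: 34, 59; 0.833: 55, 44; 1.50: 75, 20; 3.00: 92, 6; 6.00: 96, 2

(standard deviation of a reading: 2 percentage points)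

* whether the average number of monomer units in a chain (chains begun, living or dead) reaches 7.0 by 10 h (no / yes)
* average number of monomer units in a chain (chains begun, living or dead) at 10 h

- the average divides the monomer in chains by the number of chains begun, living and dead together
- the earlier runs do not show the number of chains; that part of a forecast is a guess

We solve the two ends. At one end, transfer agent stops a chain and starts another, so the chains begun in the flask would number initiator plus transfer agent, with a length of 10.2 at full conversion. Growing chains would stay at the initiator charge, and the late pseudo-first-order slopes of the logarithm of free monomer, summer over midnight, would stand at 2.17. At the other end, transfer agent stops a chain and starts none, so growing chains fall to initiator minus transfer agent and that ratio becomes 4.38.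

The readings give 0.209 /h for midnight and 0.803 /h for summer. Their ratio of 3.85 is higher than the first end's and lower than the second end's, though the summer reading of 6% carries a scatter of 2 percentage points. We commit to the second end, the nearer of the two.

We carry the budget length, free monomer charged divided by initiator charged: 14.7 for the flask. Once initiator in the flask has reacted, with one chain begun per initiator, length is budget length times the fraction of free monomer reacted. Midnight's late slope, scaled to the flask's growing chains, gives a fall of 4.95 in the logarithm of free monomer by 10 h, an estimate of 0.708% free monomer left. So we expect a length near 14.7, and 7.0 needs 47.6% reacted.

The forecast says yes and 11, adding “Chain count is a guess.” Our answer to the first question is the same, but our length is longer.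

The flask gives yes and 14.7.

    free monomer + initiator → living end + monomer in chains (k = 0.00440 /M/s)
    free monomer + living end → monomer in chains + living end, rate k2*[living end]*[free monomer] (k = 0.00793 /M/s)
    living end + transfer agent → dead chain (kL = 0.0484 /M/s)
    2 free monomer → self-condensation product (k = 2.59 × 10⁻⁶ /M/s)
    living end + free monomer → dead end A (k = 2.87 × 10⁻⁵ /M/s)
    2 initiator → spent initiator B (k = 9.75 × 10⁻⁴ /M/s)

At the start of the flask, the step from free monomer and initiator to living end used initiator 33 times as fast as the step to spent initiator B. The length at 10 h stands at 14.7 against a budget length of 14.7, and 7.0 was reached at 1.06 h, with 47.4% of the free monomer reacted against the 47.6% reckoned.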